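**Retrosynthetic overview**
- Endgame: the methoxy group and its (S) centre come last, by enolate hydroxylation with a chiral oxaziridine and O-methylation of the ring-opened, silyl-protected 1,3-dione. The Z-diene side chain comes from a Wittig reaction on a 1-acetylcyclopentene.
- Key disconnection: the cyclopentene is cut at two ring bonds, the one from the diene-bearing sp2 carbon to the ring CH and the one from the ring CH2 to the carbinol carbon. This gives a three-carbon vinylcarbenoid (from 3-diazopent-4-en-2-one) and the enol-ether C=C of a 4H-pyran.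
- Enabling feature: the carbinol carbon (OH, CH3) and the neighbouring ring CH, which carries the CH2 link to C2 of the dione, are cis. The atoms O–C(CH3)–CH–CH2–C2=C3 therefore close a six-membered ring with a dione enol oxygen, and the two cyclopentene carbons become the C2=C3 enol-ether bond of 2-methyl-4,6,7,8-tetrahydro-5H-chromen-5-one.
- Ring order: cyclohexanedione ring (bought) → temporary pyran (step 1) → cyclopropane, then cyclopentene (step 5) → pyran opened by hydroxide (step 8).

Key step: step 5

Remark (assumption): Rh2(PTAD)4 in step 5 and (camphorsulfonyl)oxaziridine in step 10 are each used as the enantiomer that delivers the drawn configuration, the sense of induction being checked in a model run; the target is treated as the enol form of the 2-substituted 4-methoxycyclohexane-1,3-dione.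

**Route**

Step 1
Reactants: 1 cyclohexane-1,3-dione; 2 methyl vinyl ketone (but-3-en-2-one)
Product: 4 2-methyl-4,6,7,8-tetrahydro-5H-chromen-5-one, via triketone 3 (not isolated)
Conditions: Et3N (cat.), EtOAc, rt; then TsOH·H2O (5 mol %), PhMe, reflux, Dean–Stark
Reagents that add atoms: none
Why: Michael addition gives 2-(3-oxobutyl)cyclohexane-1,3-dione 3, whose enol oxygen adds to the side-chain ketone and loses water under acid (hemiketal formation and dehydration) to give the bicyclic enol ether, with no stereocentre formed.

Step 2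
Reactants: 5 pentane-2,4-dione
Product: 6 3-diazopentane-2,4-dione
Conditions: 4-acetamidobenzenesulfonyl azide, Et3N, MeCN, 0 °C → rt
Reagents that add atoms: 4-acetamidobenzenesulfonyl azide, CC(=O)Nc1ccc(cc1)S(=O)(=O)N=[N+]=[N-]
Why: Regitz diazo transfer to an active methylene compound.

Step 3
Reactants: 6 3-diazopentane-2,4-dione
Product: 7 3-diazo-4-hydroxypentan-2-one (racemic)
Conditions: NaBH4 (0.3 equiv), MeOH, −10 °C
Reagents that add atoms: none
Why: borohydride reduction of one of the two equivalent ketones, held at the mono-reduction stage by substoichiometric hydride and low temperature; the carbinol centre is removed in step 4, so the racemate suffices.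

Step 4
Reactants: 7 3-diazo-4-hydroxypentan-2-one
Product: 8 3-diazopent-4-en-2-one
Conditions: POCl3, Et3N, CH2Cl2, 0 °C; used at once as a cold solution
Reagents that add atoms: none
Why: dehydration of a β-hydroxy-α-diazo carbonyl compound through its dichlorophosphate (β-elimination), the usual entry to vinyldiazocarbonyl compounds.

Step 5
Reactants: 4 2-methyl-4,6,7,8-tetrahydro-5H-chromen-5-one; 8 3-diazopent-4-en-2-one
Product: 10 (3aS,9aR)-1-acetyl-3a-methyl-3,3a,5,6,7,9a-hexahydrocyclopenta[b]chromen-8(9H)-one, via vinylcyclopropane 9 (not isolated)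
Conditions: 4 (1.5 equiv), Rh2(PTAD)4 (1 mol %; ligand enantiomer chosen for the (3aS,9aR)-product), PhCF3, −30 °C, slow addition of 8; then CH2Cl2, Et2AlCl (3 equiv), −78 → −30 °C
Reagents that add atoms: none
Why: Rh2(PTAD)4 turns 8 into a donor/acceptor vinylcarbenoid of divalent rhodium, whose carbenoid carbon is attacked by the electron-rich CH terminus (C3) of the enol ether of 4 and closes to the donor–acceptor vinylcyclopropane 9 ([2+1] closure of the three-membered ring); Et2AlCl on the acetyl oxygen then breaks the bond between the acetyl/vinyl carbon and the O,CH3-substituted carbon to an oxocarbenium ion and an aluminium dienolate, whose vinyl terminus adds to the oxocarbenium carbon (5-exo-trig, enolendo closure of the cyclopentene). Net, the C1–C9a and C3–C3a bonds of 10 are formed in one flask. The closest known reaction type is the formal [3+2] annulation of rhodium vinylcarbenoids with vinyl ethers (cyclopropanation, then Lewis-acid ring expansion of the 2-alkoxy-1-vinylcyclopropane). C9a is set in the cyclopropanation by the chiral carboxylate ligands, which select one face of the flat, achiral pyran, and C3a follows from it, because the three-atom tether can reach the oxocarbenium carbon only from the face that already carries the new C–C bond (cis 5/6 fusion). The step needs attack at the enol-ether C2=C3 bond only (the C4a=C8a bond is a tetrasubstituted, electron-poor vinylogous ester), at the carbenoid carbon and not at the vinyl terminus (donor carboxylate ligands, non-polar medium, low temperature), and C- instead of O-closure of the zwitterion (aluminium on the enolate oxygen).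

Step 6
Reactants: 11 5-bromo-2-methylpent-2-ene; 12 triphenylphosphine
Product: 13 (4-methylpent-3-en-1-yl)triphenylphosphonium bromide
Conditions: MeCN, reflux
Reagents that add atoms: none
Why: SN2 quaternization of the phosphine by a primary alkyl bromide.

Step 7
Reactants: 10 tricyclic methyl ketone; 13 (4-methylpent-3-en-1-yl)triphenylphosphonium bromide
Product: 15 (3aS,9aR)-3a-methyl-1-[(2Z)-6-methylhepta-2,5-dien-2-yl]-3,3a,5,6,7,9a-hexahydrocyclopenta[b]chromen-8(9H)-one, via phosphorus ylide 14 (not isolated)
Conditions: 13, NaN(SiMe3)2, THF, −78 → 0 °C; then 10, −78 °C → rt; chromatography on AgNO3-impregnated silica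
Reagents that add atoms: none
Why: salt-free Wittig olefination of the methyl ketone, in which the ylide substituent is expected to end up cis to the larger ketone substituent (the cyclopentenyl ring), which is the Z isomer, while the deactivated vinylogous ester carbonyl should not react.

Step 8
Reactants: 15 tricyclic Z-diene
Product: 17 3-hydroxy-2-{[(1R,5S)-5-hydroxy-5-methyl-2-[(2Z)-6-methylhepta-2,5-dien-2-yl]cyclopent-2-en-1-yl]methyl}cyclohex-2-en-1-one, via potassium enolate 16 (not isolated)
Conditions: KOH, EtOH/H2O, 70 °C; then 1 M HCl to pH 4, 0 °C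
Reagents that add atoms: potassium hydroxide, [K+].[OH-]
Why: vinylogous saponification (hydroxide addition–elimination at C4a) expels the tertiary alkoxide with the C3a–O bond intact, so the carbinol configuration is kept, the stable dione enolate drives the opening, and no base-sensitive stereocentre is present yet.

Step 9
Reactants: 17 ring-opened dione
Product: 18 2-{[(1R,5S)-5-methyl-2-[(2Z)-6-methylhepta-2,5-dien-2-yl]-5-(triethylsilyloxy)cyclopent-2-en-1-yl]methyl}-3-(triethylsilyloxy)cyclohex-2-en-1-one
Conditions: Et3SiOTf (2.4 equiv), 2,6-lutidine, CH2Cl2, −78 °C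
Reagents that add atoms: triethylsilyl trifluoromethanesulfonate, CC[Si](CC)(CC)OS(=O)(=O)C(F)(F)F
Why: O-silylation of the enol and of the tertiary alcohol; the 2-substituted dione is locally symmetric, so either enol oxygen gives the same silyl enol ether, and the tertiary oxygen is kept from re-closing the pyran in step 10.

Step 10
Reactants: 18 bis(triethylsilyl) compound
Product: 20 (6S)-6-hydroxy-2-{[(1R,5S)-5-methyl-2-[(2Z)-6-methylhepta-2,5-dien-2-yl]-5-(triethylsilyloxy)cyclopent-2-en-1-yl]methyl}-3-(triethylsilyloxy)cyclohex-2-en-1-one, via lithium enolate 19 (not isolated)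
Conditions: LiN(i-Pr)2, THF, −78 °C; (camphorsulfonyl)oxaziridine of the appropriate hand for the (6S)-alcohol, −78 → −40 °C; AcOH, −78 °C
Reagents that add atoms: (camphorsulfonyl)oxaziridine (stereocentres left unspecified in the SMILES), CC1(C)C2CCC13CS(=O)(=O)N4OC34C2
Why: kinetic α'-deprotonation of the 3-silyloxy enone at C6 and hydroxylation of the enolate by the chiral N-sulfonyloxaziridine (Davis oxidation), the new C6 centre being set by the reagent because the other stereocentres are too remote to bias the enolate faces.

Step 11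
Reactants: 20 (6S)-α'-hydroxy ketone
Product: 21 (6S)-6-methoxy-2-{[(1R,5S)-5-methyl-2-[(2Z)-6-methylhepta-2,5-dien-2-yl]-5-(triethylsilyloxy)cyclopent-2-en-1-yl]methyl}-3-(triethylsilyloxy)cyclohex-2-en-1-one
Conditions: MeI, Ag2O, 4 Å MS, CH2Cl2, rt, dark
Reagents that add atoms: iodomethane, CI
Why: Purdie methylation, a silver-oxide-mediated O-alkylation without strong base, so that the α-alkoxy ketone centre should not epimerize and the silyl enol ether should survive.

Step 12
Reactants: 21 (6S)-α'-methoxy ketone
Product: 22 (4S)-3-hydroxy-2-{[(1R,5S)-5-hydroxy-5-methyl-2-[(2Z)-6-methylhepta-2,5-dien-2-yl]cyclopent-2-en-1-yl]methyl}-4-methoxycyclohex-2-en-1-one (CNP0148956.1)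
Conditions: HF·pyridine, pyridine, THF, 0 °C
Reagents that add atoms: none
Why: fluoride cleavage of both Si–O bonds under buffered conditions frees the dione enol and the tertiary alcohol without base at the α-methoxy centre and without acid strong enough to ionize the carbinol or re-close the pyran.

**Compound list**
1 | cyclohexane-1,3-dione | O=C1CCCC(=O)C1 | starting material
2 | methyl vinyl ketone (but-3-en-2-one) | CC(=O)C=C | starting material
3 | 2-(3-oxobutyl)cyclohexane-1,3-dione | CC(=O)CCC1C(=O)CCCC1=O | intermediate
4 | 2-methyl-4,6,7,8-tetrahydro-5H-chromen-5-one | CC1=CCC2=C(O1)CCCC2=O | intermediate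
5 | pentane-2,4-dione | CC(=O)CC(C)=O | starting material
6 | 3-diazopentane-2,4-dione | CC(=O)C(=[N+]=[N-])C(C)=O | intermediate
7 | 3-diazo-4-hydroxypentan-2-one (racemic) | CC(O)C(=[N+]=[N-])C(C)=O | intermediate
8 | 3-diazopent-4-en-2-one | C=CC(=[N+]=[N-])C(C)=O | intermediate
9 | 1-acetyl-1a-methyl-1-vinyl-1a,3,4,5,7,7a-hexahydro-1H-cyclopropa[b]chromen-6-one, cyclopropane cis-fused to the pyran, acetyl drawn anti to the pyran ring (this centre becomes sp2 in 10) | O=C1CCCC2=C1C[C@@H]3[C@](C(C)=O)(C=C)[C@]3(C)O2 | intermediate
10 | (3aS,9aR)-1-acetyl-3a-methyl-3,3a,5,6,7,9a-hexahydrocyclopenta[b]chromen-8(9H)-one | O=C1CCCC2=C1C[C@@H]3C(C(C)=O)=CC[C@]3(C)O2 | intermediate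
11 | 5-bromo-2-methylpent-2-ene | CC(C)=CCCBr | starting material
12 | triphenylphosphine | c1ccc(cc1)P(c1ccccc1)c1ccccc1 | starting material
13 | (4-methylpent-3-en-1-yl)triphenylphosphonium bromide | CC(C)=CCC[P+](c1ccccc1)(c1ccccc1)c1ccccc1.[Br-] | intermediate
14 | (4-methylpent-3-en-1-ylidene)triphenylphosphorane | CC(C)=CCC=P(c1ccccc1)(c1ccccc1)c1ccccc1 | intermediate
15 | (3aS,9aR)-3a-methyl-1-[(2Z)-6-methylhepta-2,5-dien-2-yl]-3,3a,5,6,7,9a-hexahydrocyclopenta[b]chromen-8(9H)-one | O=C1CCCC2=C1C[C@@H]3C(/C(C)=C\CC=C(C)C)=CC[C@]3(C)O2 | intermediate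
16 | potassium enolate of 17 | [K+].[O-]C1=C(C[C@@H]2C(/C(C)=C\CC=C(C)C)=CC[C@]2(C)O)C(=O)CCC1 | intermediate
17 | 3-hydroxy-2-{[(1R,5S)-5-hydroxy-5-methyl-2-[(2Z)-6-methylhepta-2,5-dien-2-yl]cyclopent-2-en-1-yl]methyl}cyclohex-2-en-1-one | O=C1CCCC(O)=C1C[C@@H]2C(/C(C)=C\CC=C(C)C)=CC[C@]2(C)O | intermediate
18 | 2-{[(1R,5S)-5-methyl-2-[(2Z)-6-methylhepta-2,5-dien-2-yl]-5-(triethylsilyloxy)cyclopent-2-en-1-yl]methyl}-3-(triethylsilyloxy)cyclohex-2-en-1-one | O=C1CCCC(O[Si](CC)(CC)CC)=C1C[C@@H]2C(/C(C)=C\CC=C(C)C)=CC[C@]2(C)O[Si](CC)(CC)CC | intermediate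
19 | lithium α'-enolate of 18 | [Li+].[O-]C1=CCCC(O[Si](CC)(CC)CC)=C1C[C@@H]2C(/C(C)=C\CC=C(C)C)=CC[C@]2(C)O[Si](CC)(CC)CC | intermediate
20 | (6S)-6-hydroxy derivative of 18 | O=C1[C@@H](O)CCC(O[Si](CC)(CC)CC)=C1C[C@@H]2C(/C(C)=C\CC=C(C)C)=CC[C@]2(C)O[Si](CC)(CC)CC | intermediate
21 | (6S)-6-methoxy derivative of 18 | O=C1[C@@H](OC)CCC(O[Si](CC)(CC)CC)=C1C[C@@H]2C(/C(C)=C\CC=C(C)C)=CC[C@]2(C)O[Si](CC)(CC)CC | intermediate
22 | (4S)-3-hydroxy-2-{[(1R,5S)-5-hydroxy-5-methyl-2-[(2Z)-6-methylhepta-2,5-dien-2-yl]cyclopent-2-en-1-yl]methyl}-4-methoxycyclohex-2-en-1-one | CO[C@H]1CCC(=O)C(C[C@@H]2C(/C(C)=C\CC=C(C)C)=CC[C@]2(C)O)=C1O | target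

**Step count**
Total: 12 steps. Longest linear sequence: 10 steps (steps 2, 3, 4, 5, 7, 8, 9, 10, 11, 12).

**Steps most likely to fail**

Step 5. The zwitterion may close through the acetyl oxygen and then lose the vinylogous carboxylate (aromatization to a furan). The enol ether may attack the vinyl terminus of the carbenoid (the regioisomeric annulation). The oxocarbenium ion may lose a proton instead of closing, and the face selectivity on this trisubstituted enol ether may be low. The fallback replaces the ketone acceptor by an ester, which has no nucleophilic ketone oxygen. It sets out from 4. Ethyl diazoacetate and acetaldehyde (DBU cat.) should give ethyl 2-diazo-3-hydroxybutanoate F1, and POCl3/Et3N should dehydrate it to ethyl 2-diazobut-3-enoate F2. With 4 and Rh2(S-DOSP)4 at −40 °C this should give the vinylcyclopropane ester F3, and Et2AlCl should expand it to the tricyclic ethyl ester F4. Me(MeO)NH·HCl with i-PrMgCl should convert F4 into the tricyclic N-methoxy-N-methylamide F5. Deprotonation of the vinylogous ester with LiN(i-Pr)2 (the α'-enolate protects that carbonyl), followed by MeMgBr, should then give the methyl ketone, and the route is rejoined at 10.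

Step 7. The olefination may give poor Z/E discrimination, and the ylide may enolize the methyl ketone instead of adding to it. The fallback is a Horner–Wittig sequence with a separable intermediate; it sets out from 13 and 10. Aqueous NaOH at reflux should convert 13 into (4-methylpent-3-en-1-yl)diphenylphosphine oxide F6. Its lithio derivative (n-BuLi, THF, −78 °C) should add to 10, and the adduct with the relative configuration that leads to the Z-alkene, the β-hydroxy phosphine oxide F7, is separated by chromatography. NaH in DMF should then effect stereospecific syn-elimination, and the route is rejoined at 15.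

Step 10. Face selection rests on the reagent alone and may be poor, which would give the C6 epimer, hard to remove because the other centres are remote. The bulky oxaziridine may also oxidize the lithium enolate slowly. The fallback separates the epimers enzymatically; it sets out from 18. Hydroxylation of enolate 19 with achiral 2-(phenylsulfonyl)-3-phenyloxaziridine should give 20 together with its (6R)-epimer F8. A lipase (Burkholderia cepacia lipase, vinyl acetate, MTBE), selected by screening for acylation of the 6R alcohol, should convert F8 into the (6R)-acetate F9. Unchanged 20 is separated by chromatography, and the route is rejoined at 20.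

**Further compounds**
F1 | step 5 | ethyl 2-diazo-3-hydroxybutanoate (racemic) | CCOC(=O)C(=[N+]=[N-])C(C)O
F2 | step 5 | ethyl 2-diazobut-3-enoate | CCOC(=O)C(=[N+]=[N-])C=C
F3 | step 5 | ethyl 1a-methyl-6-oxo-1-vinyl-1a,3,4,5,7,7a-hexahydro-1H-cyclopropa[b]chromene-1-carboxylate | O=C1CCCC2=C1C[C@@H]3[C@](C(=O)OCC)(C=C)[C@]3(C)O2
F4 | step 5 | ethyl (3aS,9aR)-3a-methyl-8-oxo-3,3a,5,6,7,8,9,9a-octahydrocyclopenta[b]chromene-1-carboxylate | O=C1CCCC2=C1C[C@@H]3C(C(=O)OCC)=CC[C@]3(C)O2
F5 | step 5 | (3aS,9aR)-N-methoxy-N,3a-dimethyl-8-oxo-3,3a,5,6,7,8,9,9a-octahydrocyclopenta[b]chromene-1-carboxamide | O=C1CCCC2=C1C[C@@H]3C(C(=O)N(C)OC)=CC[C@]3(C)O2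
F6 | step 7 | (4-methylpent-3-en-1-yl)diphenylphosphine oxide | CC(C)=CCCP(=O)(c1ccccc1)c1ccccc1
F7 | step 7 | β-hydroxy phosphine oxide adduct of 10 (one of the two Z-forming adducts) | O=C1CCCC2=C1C[C@@H]3C([C@](C)(O)[C@@H](CC=C(C)C)P(=O)(c4ccccc4)c4ccccc4)=CC[C@]3(C)O2
F8 | step 10 | (6R)-6-hydroxy epimer of 20 | O=C1[C@H](O)CCC(O[Si](CC)(CC)CC)=C1C[C@@H]2C(/C(C)=C\CC=C(C)C)=CC[C@]2(C)O[Si](CC)(CC)CC
F9 | step 10 | (6R)-6-acetoxy derivative of 18 | O=C1[C@H](OC(C)=O)CCC(O[Si](CC)(CC)CC)=C1C[C@@H]2C(/C(C)=C\CC=C(C)C)=CC[C@]2(C)O[Si](CC)(CC)CC
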